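## Retrosynthetic overview

1. The halogens come last. The C–Cl bond is made from a tertiary alcohol through a bromonium ion, the C–Br bond by invertive bromide opening of an (R)-epoxide, and the epoxide by reagent-controlled epoxidation of a prenyl terminus.
2. The hydroxylated side chain is made by a 1,2-metallate rearrangement of a C2–CH2CH2–Bpin unit with lithiated (R)-but-3-en-2-yl carbamate, then oxidation. The boron comes from exo-face hydroboration of a C2 exocyclic methylene (this sets C2) and one CH2 insertion.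
3. The key disconnection is C1–C2: a cobalt hydride radical cycloisomerisation of a 2-methylideneoxolane (ring A: O7–C4–C5–C6–C1) whose C4 substituent is the quaternary carbon C3 carrying a vinyl group. The one new bond closes oxolane ring B (O7–C1–C2–C3–C4) and cyclohexane ring C (C1–C6) together.
4. Enabling feature: bridgehead C1 is fully substituted and carries O7 and a methyl group, so it is the tertiary α-oxy radical obtained by adding H• to an enol ether. C2 is the fifth atom from it along C1–O7–C4–C3–C2 (a hex-5-enyl relation). C2 lies between the quaternary carbons C1 and C3, so the exocyclic alkene formed cannot migrate.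
5. The cyclisation precursor comes from geranyl-Bpin and pent-4-ynal by catalytic asymmetric allylboration (C3 and C4 in one event), then silver-catalysed 5-exo-dig hydroalkoxylation. Ring order: A first, then B and C together.

Key step: step 4

Remark: C1–C7 are the locants of the 7-oxabicyclo[2.2.1]heptane core of the target (C1 methyl-bearing bridgehead, C2 carrying the hydroxylated chain, C3 quaternary, C4 bridgehead CH, O7 the bridge). The facial sense of the phosphoric acid in step 2 is assigned by analogy with simple allylboronates; if it proves opposite, the (R)-acid is used.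

## Route

Step 1
Reactants: 1 geranyl chloride, (2E)-1-chloro-3,7-dimethylocta-2,6-diene
Product: 2 geranyl-Bpin, 2-[(2E)-3,7-dimethylocta-2,6-dien-1-yl]-4,4,5,5-tetramethyl-1,3,2-dioxaborolane
Conditions: B2pin2 (1.1 equiv), Pd2(dba)3 (0.5 mol %, zerovalent palladium), THF, 60 °C
Reagents that add atoms: bis(pinacolato)diboron, CC1(C)OB(OC1(C)C)B1OC(C)(C)C(C)(C)O1
Why: Palladium-catalysed allylic borylation through a π-allyl complex should give the linear boronate with the E geometry retained, and this geometry later fixes the relative configuration of C3 and C4.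

Step 2
Reactants: 2 geranyl-Bpin; 3 pent-4-ynal
Product: 5 (5R,6S)-6-ethenyl-6,10-dimethylundec-9-en-1-yn-5-ol, via pinacol borate ester 4 (not isolated)
Conditions: (S)-TRIP [(S)-3,3′-bis(2,4,6-triisopropylphenyl)-1,1′-binaphthyl-2,2′-diyl hydrogen phosphate] (5 mol %), 4 Å MS, toluene, −30 → 0 °C; then aq. NaHCO3
Reagents that add atoms: none
Why: Chiral-phosphoric-acid-catalysed allylboration through a closed chair transition state, in which the E geometry of 2 puts the homoprenyl chain equatorial and the methyl axial (hydroxyl syn to methyl in the zigzag drawing) and the phosphate should select the Si face of the aldehyde, so the carbinol carbon and the adjacent quaternary carbon (future C4 and C3) are set in one catalytic event.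

Step 3
Reactants: 5 (5R,6S)-6-ethenyl-6,10-dimethylundec-9-en-1-yn-5-ol
Product: 6 (2R)-2-[(3S)-3,7-dimethylocta-1,6-dien-3-yl]-5-methylideneoxolane
Conditions: Ag2CO3 (10 mol %, monovalent silver), benzene, 80 °C; filtration through basic alumina, used at once
Reagents that add atoms: none
Why: Silver-catalysed 5-exo-dig hydroalkoxylation (cycloisomerisation) of a 4-pentyn-1-ol under neutral conditions should give the exocyclic enol ether (ring A) without touching the alkenes or any stereocentre.

Step 4
Reactants: 6 (2R)-2-[(3S)-3,7-dimethylocta-1,6-dien-3-yl]-5-methylideneoxolane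
Product: 7 (1S,3S,4R)-1,3-dimethyl-2-methylidene-3-(4-methylpent-3-en-1-yl)-7-oxabicyclo[2.2.1]heptane
Conditions: Co(salen)Cl (5 mol %, trivalent cobalt; salen = N,N′-bis(3,5-di-tert-butylsalicylidene)cyclohexane-1,2-diaminate), PhSiH3 (6 mol %), dry degassed benzene, 25–50 °C, Ar
Reagents that add atoms: none
Why: Proposed new method: the silane turns the trivalent cobalt chloride into a cobalt hydride, which transfers a hydrogen atom to the CH2 terminus of the enol ether (or, after reversible isomerisation, to C6 of the endocyclic enol ether) and so generates the tertiary 2-methyloxolan-2-yl radical at C1; this nucleophilic α-oxygenated radical adds to the internal carbon of the vinyl group on C3, and divalent cobalt then removes the only β-hydrogen (on C2) of the resulting primary radical, which releases the exocyclic alkene and returns the hydride, so that the step is a redox-neutral isomerisation. The closest known reaction types are the Co(salen)-catalysed hydrogen-atom-transfer cycloisomerisation of 1,6-dienes, the hydrogen-atom-transfer coupling of enol ethers through α-oxy radicals, and the tin hydride closure of 5-propargylpyrrolidin-2-yl radicals to 2-methylidene-7-azabicyclo[2.2.1]heptanes. The one new bond closes oxolane ring B in the 5-exo-trig mode (C1–O7–C4–C3–C2) and, because C1 and C4 are already tied through C5–C6, cyclohexane ring C at the same time (6-exo-trig along C1–C6–C5–C4–C3–C2). C1 is set by substrate control from C4, since the tether can only reach the radical from the face cis to the C4–C3 bond, and the configuration of C3 then places its methyl endo and its chain exo; C2 stays trigonal and is set in step 5. The step needs hydrogen-atom transfer to the enol ether in preference to the vinyl and prenyl groups (the electron-rich 1,1-disubstituted enol ether is the best hydrogen-atom acceptor) and 5-exo in preference to 6-endo closure (stereoelectronic preference of hex-5-enyl radicals, reinforced by the quaternary C3 in the tether). The product alkene lies between the quaternary carbons C1 and C3 and has no allylic hydrogen on the ring, so the catalyst cannot move it and it should accumulate.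

Step 5
Reactants: 7 (1S,3S,4R)-1,3-dimethyl-2-methylidene-3-(4-methylpent-3-en-1-yl)-7-oxabicyclo[2.2.1]heptane
Product: 8 2-{[(1S,2S,3S,4R)-1,3-dimethyl-3-(4-methylpent-3-en-1-yl)-7-oxabicyclo[2.2.1]heptan-2-yl]methyl}-4,4,5,5-tetramethyl-1,3,2-dioxaborolane
Conditions: HBpin (1.5 equiv), RhCl(PPh3)3 (3 mol %, monovalent rhodium), THF, 25 °C
Reagents that add atoms: pinacolborane, CC1(C)OBOC1(C)C
Why: Rhodium-catalysed anti-Markovnikov hydroboration engages the 1,1-disubstituted alkene but not the trisubstituted prenyl alkene, and the metal should bind on the exo face (the side of O7, away from the C5–C6 bridge) and deliver hydrogen to C2 there, so the borylmethyl group ends endo and cis to the C3 methyl, as the target requires.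

Step 6
Reactants: 8 the C2-methyl boronic ester
Product: 10 2-{2-[(1S,2S,3S,4R)-1,3-dimethyl-3-(4-methylpent-3-en-1-yl)-7-oxabicyclo[2.2.1]heptan-2-yl]ethyl}-4,4,5,5-tetramethyl-1,3,2-dioxaborolane, via chloromethyl boronate complex 9 (not isolated)
Conditions: BrCH2Cl (2 equiv), n-BuLi (1.8 equiv), THF, −78 → 25 °C
Reagents that add atoms: bromochloromethane (as chloromethyllithium made in the flask), ClCBr
Why: Matteson homologation, in which chloromethyllithium adds to boron and the primary alkyl group migrates with loss of chloride, inserts one CH2 without touching a stereocentre.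

Step 7
Reactants: 11 (R)-but-3-en-2-ol
Product: 12 (2R)-but-3-en-2-yl N,N-diisopropylcarbamate
Conditions: i-Pr2NCOCl, Et3N, DMAP (cat.), CH2Cl2, reflux
Reagents that add atoms: N,N-diisopropylcarbamoyl chloride, CC(C)N(C(C)C)C(Cl)=O
Why: O-Carbamoylation of the secondary alcohol installs the directing and leaving group for the lithiation and leaves the stereocentre untouched.

Step 8
Reactants: 10 the C2-ethyl boronic ester; 12 (2R)-but-3-en-2-yl N,N-diisopropylcarbamate
Product: 16 (3S)-5-[(1S,2S,3S,4R)-1,3-dimethyl-3-(4-methylpent-3-en-1-yl)-7-oxabicyclo[2.2.1]heptan-2-yl]-3-methylpent-1-en-3-ol, via lithiated carbamate 13 (not isolated), via lithium boronate complex 14 (not isolated), via tertiary allylic boronic ester 15 (not isolated)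
Conditions: 12, s-BuLi, TMEDA, Et2O, −78 °C; then 10; MgBr2·OEt2/MeOH, −78 → 25 °C; then NaOH, H2O2, THF, 0 °C
Reagents that add atoms: hydrogen peroxide, OO
Why: Lithiation–borylation (carbamate-directed α-lithiation with retention, boronate formation with retention, stereospecific 1,2-metallate rearrangement with inversion at carbon as the carbamate leaves) followed by C–B oxidation with retention should turn the (R)-carbamate into the (S)-configured tertiary allylic alcohol under reagent control.

Step 9
Reactants: 16 the tertiary allylic alcohol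
Product: 17 triethyl{[(3S)-5-[(1S,2S,3S,4R)-1,3-dimethyl-3-(4-methylpent-3-en-1-yl)-7-oxabicyclo[2.2.1]heptan-2-yl]-3-methylpent-1-en-3-yl]oxy}silane
Conditions: TESOTf, 2,6-lutidine, CH2Cl2, −78 → 0 °C
Reagents that add atoms: triethylsilyl trifluoromethanesulfonate, CC[Si](CC)(CC)OS(=O)(=O)C(F)(F)F
Why: Silylation of the tertiary alcohol with a silyl triflate masks it, so that only the later bromohydrin hydroxyl is open to chlorination.

Step 10
Reactants: 17 the triethylsilyl ether
Product: 18 triethyl{[(3S)-5-[(1S,2S,3S,4R)-3-{2-[(2R)-3,3-dimethyloxiran-2-yl]ethyl}-1,3-dimethyl-7-oxabicyclo[2.2.1]heptan-2-yl]-3-methylpent-1-en-3-yl]oxy}silane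
Conditions: D-fructose-derived Shi ketone (1,2:4,5-di-O-isopropylidene-β-D-erythro-2,3-hexodiulo-2,6-pyranose, 30 mol %), KHSO5, K2CO3, Bu4NHSO4, Na2B4O7 buffer, MeCN/CH2(OMe)2/H2O, 0 °C
Reagents that add atoms: potassium peroxymonosulfate, [K+].[O-]S(=O)(=O)OO
Why: Shi asymmetric epoxidation, in which the chiral dioxirane reacts with the electron-rich trisubstituted alkene far faster than with the monosubstituted vinyl group and the spiro transition state of the D-fructose-derived ketone should give the (R)-epoxide under reagent control.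

Step 11
Reactants: 18 the (R)-epoxide
Product: 19 (3S)-3-bromo-5-[(1S,2S,3S,4R)-1,3-dimethyl-2-{(3S)-3-methyl-3-[(triethylsilyl)oxy]pent-4-en-1-yl}-7-oxabicyclo[2.2.1]heptan-3-yl]-2-methylpentan-2-ol
Conditions: Li2NiBr4 (2 equiv, divalent nickel), THF, 0 → 25 °C; then H2O
Reagents that add atoms: dilithium tetrabromonickelate, [Li+].[Li+].[Ni+2].[Br-].[Br-].[Br-].[Br-]
Why: Nucleophilic epoxide opening by soft bromide, where the tertiary carbon cannot be attacked in a bimolecular sense and the weak Lewis acidity disfavours ionisation, should place bromide on the secondary carbon with inversion and give the (S)-bromide.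

Step 12
Reactants: 19 the bromohydrin
Product: 20 {[(3S)-5-[(1S,2S,3S,4R)-3-[(3S)-3-bromo-4-chloro-4-methylpentyl]-1,3-dimethyl-7-oxabicyclo[2.2.1]heptan-2-yl]-3-methylpent-1-en-3-yl]oxy}triethylsilane
Conditions: 1-chloro-N,N,2-trimethylprop-1-en-1-amine (1.5 equiv), CH2Cl2, 0 → 25 °C
Reagents that add atoms: 1-chloro-N,N,2-trimethylprop-1-en-1-amine, CC(C)=C(Cl)N(C)C
Why: Deoxychlorination of a tertiary alcohol with an α-chloroenamine under neutral conditions, in which the alkoxy-iminium group leaves with help from the neighbouring bromine and chloride should open the bromonium ion at the tertiary carbon, so the C–Br stereocentre is retained.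

Step 13
Reactants: 20 the silyl-protected bromochloride
Product: 21 (3S)-5-[(1S,2S,3S,4R)-3-[(3S)-3-bromo-4-chloro-4-methylpentyl]-1,3-dimethyl-7-oxabicyclo[2.2.1]heptan-2-yl]-3-methylpent-1-en-3-ol
Conditions: HF·pyridine, pyridine, THF, 0 °C
Reagents that add atoms: none
Why: Fluoride-mediated cleavage of the silyl ether under buffered conditions should spare the tertiary chloride, the secondary bromide and the tertiary allylic alcohol.

## Compound list

1 | geranyl chloride, (2E)-1-chloro-3,7-dimethylocta-2,6-diene | CC(C)=CCC/C(C)=C/CCl | starting material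
2 | geranyl-Bpin, 2-[(2E)-3,7-dimethylocta-2,6-dien-1-yl]-4,4,5,5-tetramethyl-1,3,2-dioxaborolane | CC(C)=CCC/C(C)=C/CB1OC(C)(C)C(C)(C)O1 | intermediate
3 | pent-4-ynal | C#CCCC=O | starting material
4 | pinacol borate ester of 5, 2-{[(5R,6S)-6-ethenyl-6,10-dimethylundec-9-en-1-yn-5-yl]oxy}-4,4,5,5-tetramethyl-1,3,2-dioxaborolane | C#CCC[C@@H](OB1OC(C)(C)C(C)(C)O1)[C@@](C)(CCC=C(C)C)C=C | intermediate (not isolated)
5 | (5R,6S)-6-ethenyl-6,10-dimethylundec-9-en-1-yn-5-ol | C#CCC[C@@H](O)[C@@](C)(CCC=C(C)C)C=C | intermediate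
6 | (2R)-2-[(3S)-3,7-dimethylocta-1,6-dien-3-yl]-5-methylideneoxolane | C=C1CC[C@@H](O1)[C@@](C)(CCC=C(C)C)C=C | intermediate
7 | (1S,3S,4R)-1,3-dimethyl-2-methylidene-3-(4-methylpent-3-en-1-yl)-7-oxabicyclo[2.2.1]heptane | C=C1[C@](C)(CCC=C(C)C)[C@H]2CC[C@]1(C)O2 | intermediate
8 | 2-{[(1S,2S,3S,4R)-1,3-dimethyl-3-(4-methylpent-3-en-1-yl)-7-oxabicyclo[2.2.1]heptan-2-yl]methyl}-4,4,5,5-tetramethyl-1,3,2-dioxaborolane | CC1(C)OB(C[C@H]2[C@](C)(CCC=C(C)C)[C@H]3CC[C@]2(C)O3)OC1(C)C | intermediate
9 | lithium chloromethyl boronate complex of 8 (boron carries the chloromethyl group, the C2-methyl group and the pinacolate) | [Li+].ClC[B-]1(C[C@H]2[C@](C)(CCC=C(C)C)[C@H]3CC[C@]2(C)O3)OC(C)(C)C(C)(C)O1 | intermediate (not isolated)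
10 | 2-{2-[(1S,2S,3S,4R)-1,3-dimethyl-3-(4-methylpent-3-en-1-yl)-7-oxabicyclo[2.2.1]heptan-2-yl]ethyl}-4,4,5,5-tetramethyl-1,3,2-dioxaborolane | CC1(C)OB(CC[C@H]2[C@](C)(CCC=C(C)C)[C@H]3CC[C@]2(C)O3)OC1(C)C | intermediate
11 | (R)-but-3-en-2-ol | C=C[C@@H](C)O | starting material
12 | (2R)-but-3-en-2-yl N,N-diisopropylcarbamate | C=C[C@@H](C)OC(=O)N(C(C)C)C(C)C | intermediate
13 | α-lithiated carbamate (lithium in place of the carbinol hydrogen of 12, configuration retained) | C=C[C@@]([Li])(C)OC(=O)N(C(C)C)C(C)C | intermediate (not isolated)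
14 | lithium boronate complex (boron of 10 bonded to the carbamate-bearing carbon, configuration retained) | [Li+].C=C[C@@](C)(OC(=O)N(C(C)C)C(C)C)[B-]1(CC[C@H]2[C@](C)(CCC=C(C)C)[C@H]3CC[C@]2(C)O3)OC(C)(C)C(C)(C)O1 | intermediate (not isolated)
15 | tertiary allylic boronic ester, 2-[(3R)-5-[(1S,2S,3S,4R)-1,3-dimethyl-3-(4-methylpent-3-en-1-yl)-7-oxabicyclo[2.2.1]heptan-2-yl]-3-methylpent-1-en-3-yl]-4,4,5,5-tetramethyl-1,3,2-dioxaborolane | C=C[C@@](C)(B1OC(C)(C)C(C)(C)O1)CC[C@H]2[C@](C)(CCC=C(C)C)[C@H]3CC[C@]2(C)O3 | intermediate (not isolated)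
16 | (3S)-5-[(1S,2S,3S,4R)-1,3-dimethyl-3-(4-methylpent-3-en-1-yl)-7-oxabicyclo[2.2.1]heptan-2-yl]-3-methylpent-1-en-3-ol | C=C[C@@](C)(O)CC[C@H]1[C@](C)(CCC=C(C)C)[C@H]2CC[C@]1(C)O2 | intermediate
17 | triethyl{[(3S)-5-[(1S,2S,3S,4R)-1,3-dimethyl-3-(4-methylpent-3-en-1-yl)-7-oxabicyclo[2.2.1]heptan-2-yl]-3-methylpent-1-en-3-yl]oxy}silane | C=C[C@@](C)(O[Si](CC)(CC)CC)CC[C@H]1[C@](C)(CCC=C(C)C)[C@H]2CC[C@]1(C)O2 | intermediate
18 | triethyl{[(3S)-5-[(1S,2S,3S,4R)-3-{2-[(2R)-3,3-dimethyloxiran-2-yl]ethyl}-1,3-dimethyl-7-oxabicyclo[2.2.1]heptan-2-yl]-3-methylpent-1-en-3-yl]oxy}silane | C=C[C@@](C)(O[Si](CC)(CC)CC)CC[C@H]1[C@](C)(CC[C@H]3OC3(C)C)[C@H]2CC[C@]1(C)O2 | intermediate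
19 | (3S)-3-bromo-5-[(1S,2S,3S,4R)-1,3-dimethyl-2-{(3S)-3-methyl-3-[(triethylsilyl)oxy]pent-4-en-1-yl}-7-oxabicyclo[2.2.1]heptan-3-yl]-2-methylpentan-2-ol | C=C[C@@](C)(O[Si](CC)(CC)CC)CC[C@H]1[C@](C)(CC[C@H](Br)C(C)(C)O)[C@H]2CC[C@]1(C)O2 | intermediate
20 | {[(3S)-5-[(1S,2S,3S,4R)-3-[(3S)-3-bromo-4-chloro-4-methylpentyl]-1,3-dimethyl-7-oxabicyclo[2.2.1]heptan-2-yl]-3-methylpent-1-en-3-yl]oxy}triethylsilane | C=C[C@@](C)(O[Si](CC)(CC)CC)CC[C@H]1[C@](C)(CC[C@H](Br)C(C)(C)Cl)[C@H]2CC[C@]1(C)O2 | intermediate
21 | (3S)-5-[(1S,2S,3S,4R)-3-[(3S)-3-bromo-4-chloro-4-methylpentyl]-1,3-dimethyl-7-oxabicyclo[2.2.1]heptan-2-yl]-3-methylpent-1-en-3-ol | C=C[C@@](C)(O)CC[C@H]1[C@](C)(CC[C@H](Br)C(C)(C)Cl)[C@H]2CC[C@]1(C)O2 | target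

## Step count and risks

Total step count: 13. Longest linear sequence: 12 steps (steps 1–6 and 8–13, from geranyl chloride); step 7 is a one-step branch that prepares carbamate 12.

Steps most likely to fail:

First, step 4 (proposed new method). The tertiary radical may be returned to the enol ether by back hydrogen transfer faster than it cyclises, so that only exo/endo isomerisation of the enol ether occurs. It may also close 6-endo onto the vinyl terminus, or hydrogen-atom transfer to the prenyl alkene may move that double bond. The fallback uses a stoichiometric radical chain of known type instead of hydrogen-atom-transfer catalysis; it sets out from 6 and comes back at 7. Benzeneselenol is added across the enol ether (PhSeH, cat. pyridinium p-toluenesulfonate, CH2Cl2, −20 °C) to give the O,Se-ketal (5R)-5-[(3S)-3,7-dimethylocta-1,6-dien-3-yl]-2-methyl-2-(phenylselanyl)oxolane F1. Irradiation with (Bu3Sn)2 (10 mol %) and PhSeSePh in benzene should generate the same C1 radical, which closes 5-exo, and the primary radical is capped by phenylselanyl transfer to give the selenide (1S,3S,4R)-1,3-dimethyl-3-(4-methylpent-3-en-1-yl)-2-[(phenylselanyl)methyl]-7-oxabicyclo[2.2.1]heptane F2 (either C2 epimer serves). Oxidation with H2O2/pyridine and syn-elimination of the selenoxide, whose only β-hydrogen is on C2, should return 7.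

Second, step 8. The lithiated allyl carbamate may be borylated at its γ-terminus, it may lose configurational integrity before it is trapped, or the 1,2-migration onto the crowded carbon may be too slow and give back the boronic ester. The fallback builds the carbinol by cross-coupling and titanium–tartrate epoxidation; it sets out from 7 and comes back at 16. Hydroboration of 7 with 9-BBN (THF, 60 °C, exo face) gives 9-{[(1S,2S,3S,4R)-1,3-dimethyl-3-(4-methylpent-3-en-1-yl)-7-oxabicyclo[2.2.1]heptan-2-yl]methyl}-9-borabicyclo[3.3.1]nonane F3. This is coupled in the same flask with (E)-3-iodo-2-methylprop-2-en-1-ol [Suzuki–Miyaura coupling, PdCl2(dppf) (divalent palladium), AsPh3, Cs2CO3, DMF/H2O] to give (2E)-4-[(1S,2S,3S,4R)-1,3-dimethyl-3-(4-methylpent-3-en-1-yl)-7-oxabicyclo[2.2.1]heptan-2-yl]-2-methylbut-2-en-1-ol F4. Sharpless epoxidation [Ti(OiPr)4 (tetravalent titanium), D-(−)-diethyl tartrate, t-BuOOH, 4 Å MS, CH2Cl2, −20 °C] should give [(2R,3R)-3-{[(1S,2S,3S,4R)-1,3-dimethyl-3-(4-methylpent-3-en-1-yl)-7-oxabicyclo[2.2.1]heptan-2-yl]methyl}-2-methyloxiran-2-yl]methanol F5. Hydride opening at the secondary epoxide carbon with i-Bu2AlH gives (2S)-4-[(1S,2S,3S,4R)-1,3-dimethyl-3-(4-methylpent-3-en-1-yl)-7-oxabicyclo[2.2.1]heptan-2-yl]-2-methylbutane-1,2-diol F6. Parikh–Doering oxidation (SO3·pyridine, DMSO, Et3N) gives (2S)-2-hydroxy-4-[(1S,2S,3S,4R)-1,3-dimethyl-3-(4-methylpent-3-en-1-yl)-7-oxabicyclo[2.2.1]heptan-2-yl]-2-methylbutanal F7, and Wittig methylenation (Ph3P=CH2) gives 16.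

Third, step 11. Ionisation toward the tertiary epoxide carbon may deliver bromide to the CMe2 carbon or lead by hydride shift to the isopropyl ketone, and the later chlorination (step 12) may then end in elimination. The fallback reverses the order of halogen introduction and bypasses both steps; it sets out from 18 and comes back at 20. The epoxide is opened by chloride at the tertiary carbon under mild Brønsted acid (pyridinium chloride, CH2Cl2, 0 °C), with the secondary C–O bond untouched, to give (3R)-2-chloro-5-[(1S,2S,3S,4R)-1,3-dimethyl-2-{(3S)-3-methyl-3-[(triethylsilyl)oxy]pent-4-en-1-yl}-7-oxabicyclo[2.2.1]heptan-3-yl]-2-methylpentan-3-ol F8. Appel bromination of the secondary alcohol with inversion [CBr4, (n-C8H17)3P, toluene, 70 °C] should then give 20.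

Further compounds
F1 | step 4 | (5R)-5-[(3S)-3,7-dimethylocta-1,6-dien-3-yl]-2-methyl-2-(phenylselanyl)oxolane (both C2 epimers) | CC1([Se]c2ccccc2)CC[C@@H](O1)[C@@](C)(CCC=C(C)C)C=C
F2 | step 4 | (1S,3S,4R)-1,3-dimethyl-3-(4-methylpent-3-en-1-yl)-2-[(phenylselanyl)methyl]-7-oxabicyclo[2.2.1]heptane (both C2 epimers) | C(C1[C@](C)(CCC=C(C)C)[C@H]2CC[C@]1(C)O2)[Se]c1ccccc1
F3 | step 8 | 9-{[(1S,2S,3S,4R)-1,3-dimethyl-3-(4-methylpent-3-en-1-yl)-7-oxabicyclo[2.2.1]heptan-2-yl]methyl}-9-borabicyclo[3.3.1]nonane | C([C@H]1[C@](C)(CCC=C(C)C)[C@H]2CC[C@]1(C)O2)B1C2CCCC1CCC2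
F4 | step 8 | (2E)-4-[(1S,2S,3S,4R)-1,3-dimethyl-3-(4-methylpent-3-en-1-yl)-7-oxabicyclo[2.2.1]heptan-2-yl]-2-methylbut-2-en-1-ol | OC/C(C)=C/C[C@H]1[C@](C)(CCC=C(C)C)[C@H]2CC[C@]1(C)O2
F5 | step 8 | [(2R,3R)-3-{[(1S,2S,3S,4R)-1,3-dimethyl-3-(4-methylpent-3-en-1-yl)-7-oxabicyclo[2.2.1]heptan-2-yl]methyl}-2-methyloxiran-2-yl]methanol | OC[C@@]1(C)O[C@@H]1C[C@H]2[C@](C)(CCC=C(C)C)[C@H]3CC[C@]2(C)O3
F6 | step 8 | (2S)-4-[(1S,2S,3S,4R)-1,3-dimethyl-3-(4-methylpent-3-en-1-yl)-7-oxabicyclo[2.2.1]heptan-2-yl]-2-methylbutane-1,2-diol | OC[C@@](C)(O)CC[C@H]1[C@](C)(CCC=C(C)C)[C@H]2CC[C@]1(C)O2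
F7 | step 8 | (2S)-2-hydroxy-4-[(1S,2S,3S,4R)-1,3-dimethyl-3-(4-methylpent-3-en-1-yl)-7-oxabicyclo[2.2.1]heptan-2-yl]-2-methylbutanal | O=C[C@@](C)(O)CC[C@H]1[C@](C)(CCC=C(C)C)[C@H]2CC[C@]1(C)O2
F8 | step 11 | (3R)-2-chloro-5-[(1S,2S,3S,4R)-1,3-dimethyl-2-{(3S)-3-methyl-3-[(triethylsilyl)oxy]pent-4-en-1-yl}-7-oxabicyclo[2.2.1]heptan-3-yl]-2-methylpentan-3-ol | C=C[C@@](C)(O[Si](CC)(CC)CC)CC[C@H]1[C@](C)(CC[C@@H](O)C(C)(C)Cl)[C@H]2CC[C@]1(C)O2
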